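**Retrosynthetic overview**
1. Target 11 ⇒ bromo-hydroxyquinone 8 + H2O2. The quinone C–O(OH) bond is made last, by perhydrolysis of a vinylogous acyl bromide (key step, new).
2. 8 ⇒ symmetric dibromide 6. This is a C–O bond formed by a self-limiting mono-hydrolysis.
3. 6 ⇒ bromanil 4 + 2 × 5-prenylindole 3. Two indole C3–quinone bonds are formed by double addition–elimination.
4. 3 ⇒ 5-bromoindole 1 + prenylstannane 2 (Stille coupling at C5).
5. Rings: none is built. Both indole bicycles and the quinone ring are bought intact.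

**Assumption:** the target has no stereocentre and no stereogenic double bond (each prenyl alkene carries two methyl groups), and the indolyl–quinone axes rotate freely. It is therefore achiral and there is no configuration to set.

**Step 1**
Reactants: 1 5-bromo-1H-indole; 2 tributyl(3-methylbut-2-en-1-yl)stannane
Product: 3 5-(3-methylbut-2-en-1-yl)-1H-indole
Conditions: Pd(PPh3)4 (5 mol %), DMF, 100 °C, 12 h
Reagents that add atoms: none
Why: Stille cross-coupling, in which zerovalent palladium inserts into C5–Br, tin transfers the allyl group, and reductive elimination at the unhindered CH2 terminus of the η3-prenyl ligand gives the linear prenyl arene with the free N–H tolerated and no stereocentre formed.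

**Step 2**
Reactants: 3 5-(3-methylbut-2-en-1-yl)-1H-indole (2.1 equiv); 4 tetrabromo-1,4-benzoquinone (bromanil)
Product: 6 2,5-dibromo-3,6-bis[5-(3-methylbut-2-en-1-yl)-1H-indol-3-yl]cyclohexa-2,5-diene-1,4-dione, via tribromo(indolyl)quinone 5 (not isolated)
Conditions: Cs2CO3 (4 equiv), MeCN, 23 °C, 4 h
Reagents that add atoms: none
Why: Base-mediated addition–elimination of indole C3 on bromanil is a known entry to 2,5-dihalo-3,6-bis(indolyl)quinones, and the first indolyl group donates into one carbonyl and shields its neighbouring carbon, so the second indole attacks the para carbon and gives the 3,6-pattern with no stereocentre formed.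

**Step 3**
Reactants: 6 2,5-dibromo-3,6-bis[5-(3-methylbut-2-en-1-yl)-1H-indol-3-yl]cyclohexa-2,5-diene-1,4-dione
Product: 8 2-bromo-5-hydroxy-3,6-bis[5-(3-methylbut-2-en-1-yl)-1H-indol-3-yl]cyclohexa-2,5-diene-1,4-dione, via Na salt of the bromohydroxyquinone 7 (not isolated)
Conditions: NaOH (2.1 equiv, 1 M aq), THF, 0 → 23 °C; then 1 M HCl to pH 3
Reagents that add atoms: NaOH, [Na+].[OH-]
Why: This is the standard haloquinone hydrolysis (addition–elimination of hydroxide on a vinylogous acyl bromide), and it stops after one exchange because the product is deprotonated at once to the vinylogous carboxylate 7, whose charge blocks the second attack that needs hot excess alkali, while the two equivalent C–Br sites of 6 allow only one product.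

**Step 4**
Reactants: 8 2-bromo-5-hydroxy-3,6-bis[5-(3-methylbut-2-en-1-yl)-1H-indol-3-yl]cyclohexa-2,5-diene-1,4-dione
Product: 11 hydroperoxycochliodinol = 2-hydroperoxy-5-hydroxy-3,6-bis[5-(3-methylbut-2-en-1-yl)-1H-indol-3-yl]cyclohexa-2,5-diene-1,4-dione, via Mg(OTf) chelate of the bromoquinonolate 9 (not isolated), via Mg(OTf) chelate of the hydroperoxyquinonolate 10 (not isolated)
Conditions: Mg(OTf)2 (1.2 equiv), urea·H2O2 (5 equiv), 2,6-lutidine (2.5 equiv), THF/DMF 5:1, −20 → 0 °C, dark, Ar; then cold pH 4 citrate buffer, no reductive quench; Sephadex LH-20 at 5 °C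
Reagents that add atoms: urea–hydrogen peroxide adduct, OO.NC(N)=O (delivers the OOH group); Mg(OTf)2, [Mg+2].[O-]S(=O)(=O)C(F)(F)F.[O-]S(=O)(=O)C(F)(F)F (atoms present only in 9 and 10)
Why: Proposed new method: chelation-activated vinylogous perhydrolysis of a bromoquinone to an isolable quinonyl hydroperoxide; divalent magnesium binds the olate oxygen and the adjacent C=O of 8 in a five-membered chelate, which cancels the deactivating charge and polarises exactly the carbonyl conjugated to the C–Br carbon, while magnesium-acidified H2O2 is deprotonated by the non-nucleophilic, hard-to-oxidise lutidine to an α-effect hydroperoxide nucleophile that adds at C–Br; the magnesium-bound enolate σ-adduct then expels bromide faster than it can close onto the O–O bond (Weitz–Scheffer epoxide path), the anhydrous peroxide source excludes competing hydroxide, and the isolated prenyl alkenes and indoles are inert to nucleophilic peroxide; the closest known reaction types are perhydrolysis of acyl chlorides or N-acyl oxazolidinones with H2O2 and base to peroxy acids and hydroxide or alkoxide addition–elimination on haloquinones; no stereocentre is formed.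

**Compound list**
1 | 5-bromo-1H-indole | Brc1ccc2[nH]ccc2c1 | starting material
2 | tributyl(3-methylbut-2-en-1-yl)stannane | CCCC[Sn](CCCC)(CCCC)CC=C(C)C | starting material
3 | 5-(3-methylbut-2-en-1-yl)-1H-indole | CC(C)=CCc1ccc2[nH]ccc2c1 | intermediate
4 | tetrabromo-1,4-benzoquinone (bromanil) | O=C1C(Br)=C(Br)C(=O)C(Br)=C1Br | starting material
5 | 2,3,5-tribromo-6-[5-(3-methylbut-2-en-1-yl)-1H-indol-3-yl]cyclohexa-2,5-diene-1,4-dione | CC(C)=CCc1ccc2[nH]cc(C3=C(Br)C(=O)C(Br)=C(Br)C3=O)c2c1 | intermediate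
6 | 2,5-dibromo-3,6-bis[5-(3-methylbut-2-en-1-yl)-1H-indol-3-yl]cyclohexa-2,5-diene-1,4-dione | CC(C)=CCc1ccc2[nH]cc(C3=C(Br)C(=O)C(c4c[nH]c5ccc(CC=C(C)C)cc45)=C(Br)C3=O)c2c1 | intermediate
7 | sodium 4-bromo-3,6-dioxo-2,5-bis[5-(3-methylbut-2-en-1-yl)-1H-indol-3-yl]cyclohexa-1,4-dien-1-olate | CC(C)=CCc1ccc2[nH]cc(C3=C([O-])C(=O)C(c4c[nH]c5ccc(CC=C(C)C)cc45)=C(Br)C3=O)c2c1.[Na+] | intermediate
8 | 2-bromo-5-hydroxy-3,6-bis[5-(3-methylbut-2-en-1-yl)-1H-indol-3-yl]cyclohexa-2,5-diene-1,4-dione | CC(C)=CCc1ccc2[nH]cc(C3=C(O)C(=O)C(c4c[nH]c5ccc(CC=C(C)C)cc45)=C(Br)C3=O)c2c1 | intermediate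
9 | Mg(OTf) O,O-chelate (olate O and adjacent C=O) of deprotonated 8 | CC(C)=CCc1ccc2[nH]cc(C3=C([O-])C(=O)C(c4c[nH]c5ccc(CC=C(C)C)cc45)=C(Br)C3=O)c2c1.[Mg+2].[O-]S(=O)(=O)C(F)(F)F | intermediate
10 | Mg(OTf) O,O-chelate of 11 deprotonated at the hydroxy group | CC(C)=CCc1ccc2[nH]cc(C3=C([O-])C(=O)C(c4c[nH]c5ccc(CC=C(C)C)cc45)=C(OO)C3=O)c2c1.[Mg+2].[O-]S(=O)(=O)C(F)(F)F | intermediate
11 | hydroperoxycochliodinol (achiral) | CC(C)=CCc1ccc2[nH]cc(C3=C(O)C(=O)C(c4c[nH]c5ccc(CC=C(C)C)cc45)=C(OO)C3=O)c2c1 | target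

**Total step count:** 4. **Longest linear sequence:** 4 (1 → 3 → 6 → 8 → 11).

**Three steps most likely to fail**

**Step 4 (the proposed new step).**
- The σ-adduct may close to a bromo-epoxide instead of losing bromide.
- The product may be reduced to cochliodinol by excess basic H2O2.
- The product may lose its O–O bond by homolysis, or it may epoxidise a prenyl group of another molecule.

The fallback uses only established operations. It sets out from 8 and comes back at 11.
- 8 is capped with MOMCl and iPr2NEt in CH2Cl2 at 0 °C. This gives the neutral electrophile 2-bromo-5-(methoxymethoxy)-3,6-bis[5-(3-methylbut-2-en-1-yl)-1H-indol-3-yl]-1,4-benzoquinone F1.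
- Separately, ozonolysis of 2,3-dimethylbut-2-ene in MeOH/CH2Cl2 at −78 °C gives the known masked hydroperoxide nucleophile 2-hydroperoxy-2-methoxypropane F2.
- F2 and Cs2CO3 in DMF at 0 °C displace the bromide of F1 by ordinary O-nucleophile addition–elimination on a haloquinone. The product is the doubly masked 2-(methoxymethoxy)-5-[(2-methoxypropan-2-yl)peroxy]quinone F3.
- AcOH/THF/H2O at 23 °C hydrolyses the peroxyketal and the vinylogous MOM ester together and gives 11.

**Step 3.**
- Over-hydrolysis to cochliodinol is possible.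
- The reaction may stall because hydroxide deprotonates the indole N–H groups.

The fallback replaces hydroxide by an anhydrous substitution–fragmentation sequence. It sets out from 6 and comes back at 7.
- 6 in dry DMF at 0 °C is treated with sodium (E)-benzaldoximate (2.1 equiv, from the oxime and NaH).
- One bromide is displaced to give the O-quinonyl (E)-benzaldoxime ether F4.
- The second equivalent of oximate fragments F4 by E2 loss of benzonitrile and gives the sodium salt 7 directly. 7 is inert to further attack.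
- Acidification as in step 3 then gives 8.

**Step 2.**
- The yield may be modest.
- Some 2,6-isomer or N-linked product may form.
- The strongly oxidising bromanil may damage the prenyl groups.

The fallback replaces halide displacement by stepwise conjugate addition and oxidation at quinone C–H positions. It sets out from 3 and comes back at 6.
- 3 (1 equiv) adds to commercial 2,5-dibromo-1,4-benzoquinone in AcOH/THF at 23 °C. This gives 2,5-dibromo-3-[5-(3-methylbut-2-en-1-yl)-1H-indol-3-yl]benzene-1,4-diol F5.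
- DDQ oxidises F5 to 2,5-dibromo-3-[5-(3-methylbut-2-en-1-yl)-1H-indol-3-yl]-1,4-benzoquinone F6.
- A second equivalent of 3 in AcOH adds at the remaining C–H. This gives 2,5-dibromo-3,6-bis[5-(3-methylbut-2-en-1-yl)-1H-indol-3-yl]benzene-1,4-diol F7.
- DDQ oxidises F7 to 6.

**Further compounds**
F1 | step 4 | 2-bromo-5-(methoxymethoxy)-3,6-bis[5-(3-methylbut-2-en-1-yl)-1H-indol-3-yl]cyclohexa-2,5-diene-1,4-dione | CC(C)=CCc1ccc2[nH]cc(C3=C(OCOC)C(=O)C(c4c[nH]c5ccc(CC=C(C)C)cc45)=C(Br)C3=O)c2c1
F2 | step 4 | 2-hydroperoxy-2-methoxypropane | COC(C)(C)OO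
F3 | step 4 | 2-(methoxymethoxy)-5-[(2-methoxypropan-2-yl)peroxy]-3,6-bis[5-(3-methylbut-2-en-1-yl)-1H-indol-3-yl]cyclohexa-2,5-diene-1,4-dione | CC(C)=CCc1ccc2[nH]cc(C3=C(OCOC)C(=O)C(c4c[nH]c5ccc(CC=C(C)C)cc45)=C(OOC(C)(C)OC)C3=O)c2c1
F4 | step 3 | (E)-benzaldehyde O-{4-bromo-3,6-dioxo-2,5-bis[5-(3-methylbut-2-en-1-yl)-1H-indol-3-yl]cyclohexa-1,4-dien-1-yl}oxime | CC(C)=CCc1ccc2[nH]cc(C3=C(O/N=C/c6ccccc6)C(=O)C(c4c[nH]c5ccc(CC=C(C)C)cc45)=C(Br)C3=O)c2c1
F5 | step 2 | 2,5-dibromo-3-[5-(3-methylbut-2-en-1-yl)-1H-indol-3-yl]benzene-1,4-diol | CC(C)=CCc1ccc2[nH]cc(-c3c(O)c(Br)cc(O)c3Br)c2c1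
F6 | step 2 | 2,5-dibromo-3-[5-(3-methylbut-2-en-1-yl)-1H-indol-3-yl]cyclohexa-2,5-diene-1,4-dione | CC(C)=CCc1ccc2[nH]cc(C3=C(Br)C(=O)C=C(Br)C3=O)c2c1
F7 | step 2 | 2,5-dibromo-3,6-bis[5-(3-methylbut-2-en-1-yl)-1H-indol-3-yl]benzene-1,4-diol | CC(C)=CCc1ccc2[nH]cc(-c3c(O)c(Br)c(-c4c[nH]c5ccc(CC=C(C)C)cc45)c(O)c3Br)c2c1
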